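A direct plan would keep the arene of 4,5-dibromophthalic anhydride A1 and reach the indole by ring contraction: Curtius nitrogen insertion to anthranilate A2, malonylation and Dieckmann closure to quinolinone A3, diazo transfer to A4, Wolff contraction to acid A5, decarboxylation to oxindole A6, deoxybromination to A7, then C3 bromination.
Weakest would be the build-up of the six-membered lactam: four steps for a ring made only to be contracted, with two carbons lost as CO2.
The Wolff contraction would be a late photolysis of a diazo compound beside two aryl bromides, giving a labile acid whose one stereocentre would form racemic and vanish at once.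
The deoxybromination of lactam A6 would be least welcome on late material: the N–H 2-bromoindole A7 would be acid-labile and prone to oligomerise.

**Plan of the new route**
The retrosynthesis first trades all four bromines for what an electrophile displaces: H at C2 and C3, SiMe3 at C5 and C6 (indole 11).
It then cuts C3a–C7a, C4–C5 and C6–C7 in one [2+2+2] disconnection, leaving the acyclic ynamide-diyne 6 and bis(trimethylsilyl)acetylene 7.
Both rings arise together in step 4; no starting material holds either ring.
The feature used is the vicinal C5/C6 dibromide flanked by C4–H and C7–H on a benzene ring fused to a five-membered ring whose N1–C2–C3 chain is a three-atom tether. C5–C6 is therefore a symmetrical alkyne, and the pattern is fixed by connectivity.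
No lactam is built or contracted, no diazo compound or photolysis is used, no C3-unsubstituted 2-bromoindole is handled, and no stereocentre is formed.

Key step: step 4

Assumption: compounds 1, 3 and 7 are taken as commercial. In step 7 the first ipso substitution is taken to occur at C5, para to N1; the opposite order would converge on the same product.

Step 1
Reactants: 1 but-3-yn-1-amine
Product: 2 N-(but-3-yn-1-yl)-4-methylbenzenesulfonamide
Conditions: TsCl (1.05 equiv), Et3N (1.5 equiv), CH2Cl2, 0 °C → rt
Reagents that add atoms: p-toluenesulfonyl chloride, Cc1ccc(cc1)S(Cl)(=O)=O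
Why: N-sulfonylation of a primary amine (sulfonamide formation); the sulfonyl group makes N–H acidic enough for the alkynylation and later stabilises the ynamide.

Step 2
Reactants: 2 N-(but-3-yn-1-yl)-4-methylbenzenesulfonamide; 3 phenyl[(trimethylsilyl)ethynyl]iodonium trifluoromethanesulfonate
Product: 5 N-(but-3-yn-1-yl)-4-methyl-N-[(trimethylsilyl)ethynyl]benzenesulfonamide, via potassium sulfonamide 4 (not isolated)
Conditions: KN(SiMe3)2 (1.05 equiv), PhMe, 0 °C; then 3 (1.1 equiv), 0 °C → rt
Reagents that add atoms: none
Why: N-alkynylation of a sulfonamide anion with an alkynyliodonium salt (conjugate addition to the β-carbon, loss of PhI to an alkylidene carbene, 1,2-shift to the ynamide); one equivalent of base removes only the N–H proton, and no copper is present that could couple the free terminal alkyne.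

Step 3
Reactants: 5 N-(but-3-yn-1-yl)-4-methyl-N-[(trimethylsilyl)ethynyl]benzenesulfonamide
Product: 6 N-(but-3-yn-1-yl)-N-ethynyl-4-methylbenzenesulfonamide
Conditions: Bu4NF (1.1 equiv), THF containing 1% H2O, −20 → 0 °C; used promptly
Reagents that add atoms: none
Why: Fluoride-induced protodesilylation of an alkynylsilane, which frees the ynamide terminus so that C7 of the arene will carry hydrogen; the N-sulfonyl ynamide should tolerate these mild conditions.

Step 4
Reactants: 6 N-(but-3-yn-1-yl)-N-ethynyl-4-methylbenzenesulfonamide; 7 bis(trimethylsilyl)acetylene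
Product: 9 1-(4-methylbenzenesulfonyl)-5,6-bis(trimethylsilyl)-2,3-dihydro-1H-indole, via cobaltacyclopentadiene 8 (not isolated)
Conditions: CpCo(CO)2 (10 mol %), degassed 7 as solvent, 6 in 7–THF added by syringe pump over 10 h, reflux (ca. 135 °C), hν (visible lamp), Ar; excess 7 recovered by distillation
Reagents that add atoms: none
Why: After loss of CO the CpCo fragment (monovalent cobalt) binds both alkynes of 6 and couples them oxidatively to the bicyclic cobaltacyclopentadiene 8 (trivalent cobalt), which forms C3a–C7a; 8 then takes up 7, by insertion into a Co–C bond or by [4+2] addition to the metallacycle diene, and reductive elimination forms C4–C5 and C6–C7 and returns the catalyst. The closest known reaction types are the CpCo(CO)2-catalysed cocyclisation of α,ω-diynes with bis(trimethylsilyl)acetylene and the metal-catalysed [2+2+2] cyclotrimerisation of N-sulfonyl ynamide-diynes to indolines. The five-membered nitrogen ring closes in the oxidative cyclometallation of the 1,6-diyne, where the three-atom tether N1–C2–C3 allows only coupling of the two internal alkyne carbons, and the benzene ring closes when the third alkyne is stitched between the cobalt-bound carbons C4 and C7. No stereocentre is formed. The step needs crossed cocyclisation instead of self-oligomerisation of 6, which should be secured because 7 is too hindered to trimerise with itself yet is present as solvent, while 6 is kept at low stationary concentration. Regiochemistry cannot go wrong, since 7 is symmetrical and its two silicon-bearing carbons must become the adjacent positions C5 and C6 between C4–H and C7–H.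

Step 5
Reactants: 9 1-(4-methylbenzenesulfonyl)-5,6-bis(trimethylsilyl)-2,3-dihydro-1H-indole
Product: 10 1-(4-methylbenzenesulfonyl)-5,6-bis(trimethylsilyl)-1H-indole
Conditions: DDQ (1.5 equiv), PhMe, 100 °C; filtration through basic Al2O3
Reagents that add atoms: none
Why: Quinone dehydrogenation of an indoline (hydride abstraction from benzylic C3, proton loss from C2) driven by aromatisation; the aryl–silicon bonds are not oxidised, and basic alumina removes the acidic hydroquinone before it can protodesilylate.

Step 6
Reactants: 10 1-(4-methylbenzenesulfonyl)-5,6-bis(trimethylsilyl)-1H-indole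
Product: 11 5,6-bis(trimethylsilyl)-1H-indole
Conditions: Mg turnings (10 equiv), MeOH–THF 3:1, ultrasound, rt; pH 7 phosphate buffer
Reagents that add atoms: none
Why: Reductive desulfonylation of an N-sulfonylindole by electron transfer from magnesium, which should be fast because the indolide is a good leaving group; the basic medium and the buffered work-up leave the acid-sensitive aryl–silicon bonds intact.

Step 7
Reactants: 11 5,6-bis(trimethylsilyl)-1H-indole
Product: 15 2,3,5,6-tetrabromo-1H-indole, via 3-bromo-5,6-bis(trimethylsilyl)indole 12 (not isolated), via 2,3-dibromo-5,6-bis(trimethylsilyl)indole 13 (not isolated), via 2,3,5-tribromo-6-(trimethylsilyl)indole 14 (not isolated)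
Conditions: NBS (2.05 equiv), anhydrous DMF, −40 → 0 °C, dark; then NBS (2.2 equiv), 0 → 40 °C; aq Na2S2O3–NaHCO3
Reagents that add atoms: N-bromosuccinimide, O=C1CCC(=O)N1Br
Why: Electrophilic bromination of the indole at C3 and then C2 is followed by two ipso-bromodesilylations, in which attack at the silicon-bearing carbons is favoured by the β-silyl-stabilised arenium ion and outruns attack at C4–H and C7–H, so the benzenoid bromines can only enter at C5 and C6; NBS releases no HBr that could protodesilylate, and the thiosulfate quench returns any N-bromo or 3,3-dibromoindolenine species to the indole.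

**Compound list**

1 | but-3-yn-1-amine | NCCC#C | starting material
2 | N-(but-3-yn-1-yl)-4-methylbenzenesulfonamide | Cc1ccc(cc1)S(=O)(=O)NCCC#C | intermediate
3 | phenyl[(trimethylsilyl)ethynyl]iodonium trifluoromethanesulfonate | C[Si](C)(C)C#C[I+]c1ccccc1.[O-]S(=O)(=O)C(F)(F)F | starting material
4 | potassium (but-3-yn-1-yl)(4-methylbenzenesulfonyl)azanide | Cc1ccc(cc1)S(=O)(=O)[N-]CCC#C.[K+] | intermediate
5 | N-(but-3-yn-1-yl)-4-methyl-N-[(trimethylsilyl)ethynyl]benzenesulfonamide | Cc1ccc(cc1)S(=O)(=O)N(CCC#C)C#C[Si](C)(C)C | intermediate
6 | N-(but-3-yn-1-yl)-N-ethynyl-4-methylbenzenesulfonamide | Cc1ccc(cc1)S(=O)(=O)N(CCC#C)C#C | intermediate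
7 | bis(trimethylsilyl)acetylene | C[Si](C)(C)C#C[Si](C)(C)C | starting material
8 | cyclopentadienyl cobaltacyclopentadiene fused to the N-tosylpyrroline, Co bonded to the future C4 and C7 (cyclopentadienyl ligand written as the separate anion) | Cc1ccc(cc1)S(=O)(=O)N1CCC2=C[Co+]C=C12.[cH-]1cccc1 | intermediate
9 | 1-(4-methylbenzenesulfonyl)-5,6-bis(trimethylsilyl)-2,3-dihydro-1H-indole | Cc1ccc(cc1)S(=O)(=O)N1CCc2cc([Si](C)(C)C)c([Si](C)(C)C)cc21 | intermediate
10 | 1-(4-methylbenzenesulfonyl)-5,6-bis(trimethylsilyl)-1H-indole | Cc1ccc(cc1)S(=O)(=O)n1ccc2cc([Si](C)(C)C)c([Si](C)(C)C)cc21 | intermediate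
11 | 5,6-bis(trimethylsilyl)-1H-indole | C[Si](C)(C)c1cc2cc[nH]c2cc1[Si](C)(C)C | intermediate
12 | 3-bromo-5,6-bis(trimethylsilyl)-1H-indole | C[Si](C)(C)c1cc2c(Br)c[nH]c2cc1[Si](C)(C)C | intermediate
13 | 2,3-dibromo-5,6-bis(trimethylsilyl)-1H-indole | C[Si](C)(C)c1cc2c(Br)c(Br)[nH]c2cc1[Si](C)(C)C | intermediate
14 | 2,3,5-tribromo-6-(trimethylsilyl)-1H-indole | Brc1cc2c(Br)c(Br)[nH]c2cc1[Si](C)(C)C | intermediate
15 | 2,3,5,6-tetrabromo-1H-indole | Brc1cc2[nH]c(Br)c(Br)c2cc1Br | target

Total steps: 7. Longest linear sequence: 7 steps (1 → 15).

**Steps most likely to fail**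

Step 7. The second ipso substitution may stall on a ring that by then carries three bromines. Positive bromine may also be diverted to C3 a second time, forming a 3,3-dibromoindolenine that hydrolyses on work-up. Adventitious acid may cleave a C–Si bond before bromine arrives and leave that position unsubstituted. The fallback sets out from 10 and returns at 15, and puts the bromines in while the pyrrole nitrogen is still sulfonylated. Br2 (3.3 equiv) with NaOAc in AcOH–CH2Cl2 at room temperature should effect both ipso-bromodesilylations and the C3 bromination that N-sulfonylindoles undergo, giving 3,5,6-tribromo-1-(4-methylbenzenesulfonyl)-1H-indole F1. KOH in MeOH–THF should then remove the sulfonyl group to give 3,5,6-tribromo-1H-indole F2. One equivalent of NBS in THF at −78 → 0 °C should brominate the remaining C2 position to give 15.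

Step 4. Self-oligomerisation or thermal breakdown of the terminal ynamide-diyne may outrun its capture by the hindered alkyne, and the catalyst may be drained into a cyclobutadiene complex of 7. The fallback sets out from 6 and returns at 15, with boron in place of silicon. Room-temperature cocyclisation with commercial 1,2-bis(4,4,5,5-tetramethyl-1,3,2-dioxaborolan-2-yl)ethyne under Cp*RuCl(cod) in ClCH2CH2Cl should give 1-(4-methylbenzenesulfonyl)-5,6-bis(4,4,5,5-tetramethyl-1,3,2-dioxaborolan-2-yl)-2,3-dihydro-1H-indole F3. Bromodeboronation with CuBr2 in MeOH–H2O at 80 °C should give 5,6-dibromo-1-(4-methylbenzenesulfonyl)-2,3-dihydro-1H-indole F4. DDQ in PhCl at 120 °C should give 5,6-dibromo-1-(4-methylbenzenesulfonyl)-1H-indole F5, and KOH in MeOH–THF should give 5,6-dibromo-1H-indole F6. NBS (2.05 equiv) in THF at −78 → 0 °C should then brominate C3 and C2, through 3,5,6-tribromo-1H-indole F2 in the flask, to give 15.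

Step 5. Hydride abstraction from the sulfonamide-deactivated indoline may be slow at a temperature the silanes tolerate, so that conversion stays incomplete while the acidic hydroquinone begins to protodesilylate. The fallback sets out from 9 and returns at 11; it reverses the order of oxidation and deprotection and moves the oxidation to the free amine. Na and naphthalene in THF at −78 °C should cleave the sulfonamide to 5,6-bis(trimethylsilyl)-2,3-dihydro-1H-indole F7. MnO2 in CH2Cl2 at room temperature should dehydrogenate this indoline to 11, so that 10 is bypassed.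

**Further compounds**

F1 | step 7 | 3,5,6-tribromo-1-(4-methylbenzenesulfonyl)-1H-indole | Cc1ccc(cc1)S(=O)(=O)n1cc(Br)c2cc(Br)c(Br)cc21
F2 | step 7 | 3,5,6-tribromo-1H-indole | Brc1c[nH]c2cc(Br)c(Br)cc12
F3 | step 4 | 1-(4-methylbenzenesulfonyl)-5,6-bis(4,4,5,5-tetramethyl-1,3,2-dioxaborolan-2-yl)-2,3-dihydro-1H-indole | Cc1ccc(cc1)S(=O)(=O)N1CCc2cc(B3OC(C)(C)C(C)(C)O3)c(B3OC(C)(C)C(C)(C)O3)cc21
F4 | step 4 | 5,6-dibromo-1-(4-methylbenzenesulfonyl)-2,3-dihydro-1H-indole | Cc1ccc(cc1)S(=O)(=O)N1CCc2cc(Br)c(Br)cc21
F5 | step 4 | 5,6-dibromo-1-(4-methylbenzenesulfonyl)-1H-indole | Cc1ccc(cc1)S(=O)(=O)n1ccc2cc(Br)c(Br)cc21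
F6 | step 4 | 5,6-dibromo-1H-indole | Brc1cc2cc[nH]c2cc1Br
F7 | step 5 | 5,6-bis(trimethylsilyl)-2,3-dihydro-1H-indole | C[Si](C)(C)c1cc2CCNc2cc1[Si](C)(C)C
A1 | direct plan | 4,5-dibromophthalic anhydride | O=C1OC(=O)c2cc(Br)c(Br)cc12
A2 | direct plan | methyl 2-amino-4,5-dibromobenzoate | COC(=O)c1cc(Br)c(Br)cc1N
A3 | direct plan | 6,7-dibromo-4-hydroxyquinolin-2(1H)-one | O=C1C=C(O)c2cc(Br)c(Br)cc2N1
A4 | direct plan | 6,7-dibromo-3-diazoquinoline-2,4(1H,3H)-dione | [N-]=[N+]=C1C(=O)Nc2cc(Br)c(Br)cc2C1=O
A5 | direct plan | rac-5,6-dibromo-2-oxoindoline-3-carboxylic acid | OC(=O)C1C(=O)Nc2cc(Br)c(Br)cc12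
A6 | direct plan | 5,6-dibromoindolin-2-one | O=C1Cc2cc(Br)c(Br)cc2N1
A7 | direct plan | 2,5,6-tribromo-1H-indole | Brc1cc2cc(Br)[nH]c2cc1Br
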